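Everything rests on disconnecting C7–C8: C7 is the exo-methylene carbon (C7=C14H2) on cyclohexane carbon C1, C8 the adjacent acyloxy carbinol of the side chain. This 2-substituted allylic alcohol is the retron of a Nozaki–Hiyama–Kishi coupling: C7 becomes the enol triflate of a methyl ketone on a fully oxygenated cyclohexane built from (R)-carvone, C8 the aldehyde carbon of an (S)-epoxy aldehyde. One ligand-controlled Ni/Cr step joins both fragments, forms C7–C8, and sets C8 (S) with the C7=C14 alkene already in place; a single angeloylation then gives the target.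

Key step: step 11

Remark (numbering and faces): ring C1–C6 with C1 bearing the side chain, C2-OH, C3-OAng, C4(OH)CH3, C5-OAng, C6H2; side chain C7(=C14H2), C8, C9, C10–C11 epoxide. β is the ring face of the C1 substituent, α the opposite face. Ang = angeloyl, (Z)-2-methylbut-2-enoyl.
Assumption: in step 11 the antipode of the oxazoline–sulfonamide ligand that delivers 8S is used; both antipodes are accessible from D- or L-valinol.

Step 1
Reactants: 1 (R)-(−)-carvone
Product: 2 (1R,5R)-cis-carveol (5β-ol)
Conditions: NaBH4, CeCl3·7H2O, MeOH, 0 °C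
Reagents that add atoms: none
Why: Luche 1,2-reduction, in which axial hydride delivery to the enone carbonyl should give the pseudo-equatorial 5β-alcohol cis to the C1 isopropenyl group.

Step 2
Reactants: 2 (1R,5R)-cis-carveol
Product: 3 3β,4β-epoxy-5β-alcohol (cis-carveol epoxide)
Conditions: VO(acac)2 (cat.), t-BuOOH, CH2Cl2, 0 °C → rt
Reagents that add atoms: tert-butyl hydroperoxide, CC(C)(C)OO
Why: Vanadium-catalysed hydroxyl-directed epoxidation should oxidise only the allylic-alcohol alkene (the isopropenyl group is not directed) and deliver oxygen on the face of the C5-OH, which sets C3 and C4 as the 3β,4β-epoxide.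

Step 3
Reactants: 3 3β,4β-epoxy-5β-alcohol; 4 angelic acid
Product: 5 3β,4β-epoxy-5α-angelate
Conditions: PPh3, DIAD, toluene, 0 °C → rt
Reagents that add atoms: angelic acid (4), C/C=C(C)\C(=O)O
Why: Mitsunobu esterification, in which angelate displaces the equatorial alkoxyphosphonium from the α-face (SN2, inversion at C5; an equatorial leaving group has no anti-periplanar hydrogen for E2 and the syn epoxide oxygen cannot participate) under near-neutral conditions that should leave the Z-enoate intact.

Step 4
Reactants: 5 3β,4β-epoxy-5α-angelate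
Product: 7 methyl ketone (C1 acetyl), via ozonide 6 (not isolated)
Conditions: O3, CH2Cl2, −78 °C (Sudan Red 7B end point); then Me2S, −78 °C → rt
Reagents that add atoms: ozone, [O-][O+]=O
Why: Ozonolysis should cleave the electron-rich 1,1-disubstituted isopropenyl alkene in preference to the electron-poor angelate, turning C7 into a methyl ketone with loss of one carbon as formaldehyde.

Step 5
Reactants: 7 methyl ketone
Product: 9 enol triflate (C1 = 1-(triflyloxy)vinyl), via potassium enolate 8 (not isolated)
Conditions: KHMDS, THF, −78 °C; then PhNTf2, −78 → 0 °C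
Reagents that add atoms: N-phenylbis(trifluoromethanesulfonimide), O=S(=O)(N(c1ccccc1)S(=O)(=O)C(F)(F)F)C(F)(F)F
Why: Kinetic deprotonation at the unhindered methyl group followed by O-sulfonylation (enol triflate formation) should give the terminal alkenyl triflate without enolising towards C1-H, so the C1 stereocentre is kept.

Step 6
Reactants: 9 enol triflate
Product: 12 allylic alcohol (C2=C3 and tertiary 4β-OH), via hydroxy selenide 10 (not isolated), via selenoxide 11 (not isolated)
Conditions: (PhSe)2, NaBH4, EtOH, rt → 50 °C; then THF, 30% H2O2, pyridine, 0 °C → rt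
Reagents that add atoms: none
Why: Selenide opening of the epoxide followed by selenoxide syn-elimination, in which the selenolate attacks the secondary C3 from the α-face in a trans-diaxial opening that keeps the C1 substituent equatorial, and the selenoxide can only eliminate towards C2 because C4 carries no hydrogen, so the 4β-OH stereocentre is retained.

Step 7
Reactants: 12 allylic alcohol
Product: 14 2β,3β,4β-triol, via osmate ester 13 (not isolated)
Conditions: OsO4 (1.05 equiv), TMEDA, CH2Cl2, −78 °C; then aq. Na2SO3, THF, rt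
Reagents that add atoms: osmium tetroxide, O=[Os](=O)(=O)=O
Why: Hydrogen-bond-directed dihydroxylation with OsO4·TMEDA, in which the pseudo-axial 4β-OH should deliver the reagent to the β-face of C2=C3 (the α-face is also shielded by the axial C5 angelate), setting C2 and C3 all-cis to C4-OH, while the electron-poor enol triflate and angelate alkenes react far more slowly.

Step 8
Reactants: 14 2β,3β,4β-triol; 15 angelic anhydride
Product: 17 3β,5α-bis(angelate) 2β,4β-diol enol triflate, via stannylene acetal 16 (not isolated)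
Conditions: Bu2SnO, toluene, reflux (−H2O); then 15, 0 °C → rt
Reagents that add atoms: angelic anhydride (15), C/C=C(C)\C(=O)OC(=O)/C(C)=C\C
Why: Stannylene-acetal-mediated regioselective acylation, in which the equatorial oxygen of a cis-diol (C3-O) should be acylated in preference to the axial C2-OH and the tertiary C4-OH, under neutral conditions that should keep the angelate Z.

Step 9
Reactants: 18 4-methylpent-3-en-1-ol
Product: 19 (S)-2-(3,3-dimethyloxiran-2-yl)ethan-1-ol
Conditions: L-fructose-derived Shi ketone (30 mol%), Oxone, K2CO3, Bu4NHSO4, MeCN–DMM/aq. buffer (pH 10.5), 0 °C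
Reagents that add atoms: potassium peroxymonosulfate (Oxone), [K+].[O-]S(=O)(=O)OO
Why: Shi epoxidation (chiral dioxirane, spiro transition state) of the trisubstituted alkene, with the L-fructose-derived ketone chosen because its D-fructose-derived antipode gives the R epoxide with this olefin class, so C10 should be set S by the catalyst.

Step 10
Reactants: 19 (S)-2-(3,3-dimethyloxiran-2-yl)ethan-1-ol
Product: 20 (S)-2-(3,3-dimethyloxiran-2-yl)acetaldehyde
Conditions: Dess–Martin periodinane, pyridine, CH2Cl2, 0 °C
Reagents that add atoms: none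
Why: Dess–Martin oxidation under buffered non-basic conditions should give the β,γ-epoxy aldehyde without β-elimination of the epoxide, and the crude aldehyde is used at once.

Step 11
Reactants: 17 3β,5α-bis(angelate) 2β,4β-diol enol triflate; 20 (S)-2-(3,3-dimethyloxiran-2-yl)acetaldehyde (1.5–2 equiv)
Product: 21 (8S)-allylic alcohol (8-de-O-angeloyl target)
Conditions: CrCl2, chiral oxazoline–sulfonamide ligand, Et3N, THF, rt; then 17 + 20, NiCl2·(2,9-dimethyl-1,10-phenanthroline) (cat.), rt
Reagents that add atoms: none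
Why: Ni(0) generated in situ inserts into the C7–OTf bond of 17 and passes the alkenyl group to chromium; the ligand-bound alkenylchromium(III) then adds to the aldehyde carbon of 20, forming C7–C8 with the C7=C14 double bond left in place. The closest known reaction type is the asymmetric Ni/Cr-mediated Nozaki–Hiyama–Kishi coupling of a 1-substituted alkenyl triflate (from a methyl ketone) with an aldehyde. No ring is closed. The new C8 stereocentre is set by the chiral oxazoline–sulfonamide bound to chromium (reagent control), which should override the weak 1,3-induction from the C10 epoxide centre and the remote ring centres. The step needs chemoselectivity for the aldehyde over two angelates, the epoxide and two free hydroxyls, which the low basicity and aldehyde selectivity of alkenylchromium(III) reagents secure, and it needs one aldehyde face, which the ligand secures. The fragile aldehyde 20 is used in excess so that the advanced triflate 17 is the limiting partner.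

Step 12
Reactants: 21 (8S)-allylic alcohol; 15 angelic anhydride
Product: 22 target, (1R,2S,3S,4R,5S,8S,10S)-3,5,8-tris(angeloyloxy)-10,11-epoxybisabol-7(14)-ene-2,4-diol
Conditions: 15, Cs2CO3, MeCN, 0 °C → rt
Reagents that add atoms: angelic anhydride (15), C/C=C(C)\C(=O)OC(=O)/C(C)=C\C
Why: Carbonate-mediated acylation with angelic anhydride, without a nucleophilic catalyst that would isomerise angelate to tiglate, should select the unhindered allylic C8-OH over the axial, doubly flanked C2-OH and the tertiary C4-OH.

Compound list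
1 | (R)-(−)-carvone | CC(=C)[C@H]1CC(=O)C(C)=CC1 | starting material
2 | (1R,5R)-cis-carveol (5β-OH, cis to isopropenyl) | CC(=C)[C@H]1C[C@@H](O)C(C)=CC1 | intermediate
3 | 3β,4β-epoxy-5β-alcohol (epoxide O and OH cis to the C1 isopropenyl group) | CC(=C)[C@H]1C[C@@H](O)[C@@]2(C)O[C@H]2C1 | intermediate
4 | angelic acid, (Z)-2-methylbut-2-enoic acid | C/C=C(C)\C(=O)O | starting material
5 | 3β,4β-epoxy-5α-angelate (C1 isopropenyl) | CC(=C)[C@H]1C[C@H](OC(=O)/C(C)=C\C)[C@@]2(C)O[C@H]2C1 | intermediate
6 | secondary ozonide of 5 (3-methyl-1,2,4-trioxolan-3-yl at C1, mixture at the new centre) | CC1(OCOO1)[C@H]1C[C@H](OC(=O)/C(C)=C\C)[C@@]2(C)O[C@H]2C1 | intermediate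
7 | methyl ketone (C1 acetyl; 3β,4β-epoxide; 5α-angelate) | CC(=O)[C@H]1C[C@H](OC(=O)/C(C)=C\C)[C@@]2(C)O[C@H]2C1 | intermediate
8 | potassium enolate of 7 (terminal C7=C14 enolate) | [K+].C=C([O-])[C@H]1C[C@H](OC(=O)/C(C)=C\C)[C@@]2(C)O[C@H]2C1 | intermediate
9 | enol triflate (C1 = 1-(trifluoromethanesulfonyloxy)vinyl; 3β,4β-epoxide; 5α-angelate) | C=C(OS(=O)(=O)C(F)(F)F)[C@H]1C[C@H](OC(=O)/C(C)=C\C)[C@@]2(C)O[C@H]2C1 | intermediate
10 | hydroxy selenide (3α-SePh; 4β-OH; 5α-angelate) | C=C(OS(=O)(=O)C(F)(F)F)[C@H]1C[C@H](OC(=O)/C(C)=C\C)[C@@](C)(O)[C@H]([Se]c2ccccc2)C1 | intermediate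
11 | selenoxide of 10 | C=C(OS(=O)(=O)C(F)(F)F)[C@H]1C[C@H](OC(=O)/C(C)=C\C)[C@@](C)(O)[C@H]([Se](=O)c2ccccc2)C1 | intermediate
12 | allylic alcohol (C2=C3; tertiary 4β-OH; 5α-angelate; C1 enol triflate) | C=C(OS(=O)(=O)C(F)(F)F)[C@H]1C[C@H](OC(=O)/C(C)=C\C)[C@@](C)(O)C=C1 | intermediate
13 | 2β,3β-osmate(VI) ester of 12, TMEDA complex | C=C(OS(=O)(=O)C(F)(F)F)[C@H]1C[C@H](OC(=O)/C(C)=C\C)[C@@](C)(O)[C@@H](O3)[C@H]1O[Os]3(=O)=O.CN(C)CCN(C)C | intermediate
14 | 2β,3β,4β-triol 5α-angelate enol triflate | C=C(OS(=O)(=O)C(F)(F)F)[C@H]1C[C@H](OC(=O)/C(C)=C\C)[C@@](C)(O)[C@@H](O)[C@H]1O | intermediate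
15 | angelic anhydride | C/C=C(C)\C(=O)OC(=O)/C(C)=C\C | starting material
16 | 2,3-O-dibutylstannylene acetal of 14 | C=C(OS(=O)(=O)C(F)(F)F)[C@H]1C[C@H](OC(=O)/C(C)=C\C)[C@@](C)(O)[C@@H](O3)[C@H]1O[Sn]3(CCCC)CCCC | intermediate
17 | 3β,5α-bis(angelate) 2β,4β-diol enol triflate | C=C(OS(=O)(=O)C(F)(F)F)[C@H]1C[C@H](OC(=O)/C(C)=C\C)[C@@](C)(O)[C@@H](OC(=O)/C(C)=C\C)[C@H]1O | intermediate
18 | 4-methylpent-3-en-1-ol | CC(C)=CCCO | starting material
19 | (S)-2-(3,3-dimethyloxiran-2-yl)ethan-1-ol | OCC[C@@H]1OC1(C)C | intermediate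
20 | (S)-2-(3,3-dimethyloxiran-2-yl)acetaldehyde | O=CC[C@@H]1OC1(C)C | intermediate
21 | (8S)-allylic alcohol, 3,5-di-O-angeloyl-10,11-epoxybisabol-7(14)-ene-2,4,8-triol | C=C([C@H](C[C@@H]1OC1(C)C)O)[C@H]1C[C@H](OC(=O)/C(C)=C\C)[C@@](C)(O)[C@@H](OC(=O)/C(C)=C\C)[C@H]1O | intermediate
22 | (1R,2S,3S,4R,5S,8S,10S)-3,5,8-tris(angeloyloxy)-10,11-epoxybisabol-7(14)-ene-2,4-diol | C=C([C@H](C[C@@H]1OC1(C)C)OC(=O)/C(C)=C\C)[C@H]1C[C@H](OC(=O)/C(C)=C\C)[C@@](C)(O)[C@@H](OC(=O)/C(C)=C\C)[C@H]1O | target

Total step count: 12. Longest linear sequence: 10 steps (steps 1–8, 11, 12); steps 9–10 make the aldehyde.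

Steps most likely to fail

Step 11. The β,γ-epoxy aldehyde may be opened or β-eliminated by Cr(III) and chloride before the slow alkenyl transfer takes place, and ligand control of the aldehyde face may be incomplete. The fallback postpones the epoxide; it sets out from 17 and 18 and comes back at 22. Alcohol 18 would be oxidised with Dess–Martin periodinane to 4-methylpent-3-enal F1, which would be coupled with triflate 17 under the same Ni/Cr conditions to the dienyl (8S)-alcohol F2. Angeloylation with 15 would give the triangelate diene F3. A late Shi epoxidation with the L-fructose-derived ketone would then oxidise the only electron-rich trisubstituted alkene (C10=C11) and return to 22.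

Step 3. Substitution at a carbinol flanked by the quaternary epoxide carbon may be slow, so that elimination, ester formation with retention or Z→E isomerisation of the acid takes over.

Step 12. Site selectivity may be lost by acylation of the C2-OH, or by base-induced C3→C2 acyl migration. The fallback uses a protecting group; it sets out from 17 and comes back at 22. The secondary C2-OH of 17 would be silylated (TESCl, imidazole, DMF; the tertiary C4-OH should not react) to the 2-O-triethylsilyl ether F4. The same Ni/Cr coupling with 20 would give the alcohol F5, angeloylation with 15 the triangelate silyl ether F6, and buffered HF·pyridine (THF, 0 °C) would remove the silyl group to give 22.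

Further compounds
F1 | step 11 | 4-methylpent-3-enal | CC(C)=CCC=O
F2 | step 11 | (8S)-allylic alcohol with C10=C11 alkene (10,11-deoxy analogue of 21) | C=C([C@H](CC=C(C)C)O)[C@H]1C[C@H](OC(=O)/C(C)=C\C)[C@@](C)(O)[C@@H](OC(=O)/C(C)=C\C)[C@H]1O
F3 | step 11 | triangelate with C10=C11 alkene (10,11-deoxy analogue of 22) | C=C([C@H](CC=C(C)C)OC(=O)/C(C)=C\C)[C@H]1C[C@H](OC(=O)/C(C)=C\C)[C@@](C)(O)[C@@H](OC(=O)/C(C)=C\C)[C@H]1O
F4 | step 12 | 2-O-triethylsilyl ether of 17 | C=C(OS(=O)(=O)C(F)(F)F)[C@H]1C[C@H](OC(=O)/C(C)=C\C)[C@@](C)(O)[C@@H](OC(=O)/C(C)=C\C)[C@H]1O[Si](CC)(CC)CC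
F5 | step 12 | 2-O-triethylsilyl ether of 21 | C=C([C@H](C[C@@H]1OC1(C)C)O)[C@H]1C[C@H](OC(=O)/C(C)=C\C)[C@@](C)(O)[C@@H](OC(=O)/C(C)=C\C)[C@H]1O[Si](CC)(CC)CC
F6 | step 12 | 2-O-triethylsilyl ether of 22 | C=C([C@H](C[C@@H]1OC1(C)C)OC(=O)/C(C)=C\C)[C@H]1C[C@H](OC(=O)/C(C)=C\C)[C@@](C)(O)[C@@H](OC(=O)/C(C)=C\C)[C@H]1O[Si](CC)(CC)CC
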